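**Retrosynthetic overview**
1. Target ⇒ (Si–O cleavage) ⇒ closure of the O–C-a bond by acid hydroalkoxylation of the chromene C=C of a 3-substituted N-methylflindersine; this sets C-a and C-b.
2. That chromene (2,2-dimethylpyran on quinolinone B) ⇒ Knoevenagel/oxa-6π annulation of 4-hydroxy-1-methylquinolin-2(1H)-one with a lactol that is a masked α-isopropylidene aldehyde.
3. Masked aldehyde ⇒ Mukaiyama-type addition of 2,2-dimethoxypropane to the silyl ketene acetal of a dihydropyrano[3,2-c]quinoline-2,5-dione, then lactone → lactol.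
4. Lactone ⇒ lactol from the key enantioselective intermolecular Michael addition of the same hydroxyquinolinone to (E)-5-silyloxy-5-methylhex-2-enal (sets C-c); enal ⇒ cross-metathesis of silylated 2-methylpent-4-en-2-ol with crotonaldehyde.
5. Ring order: pyran on quinolinone A as lactol/lactone (steps 3–7, opened in step 8) → 2,2-dimethylpyran on quinolinone B (step 8) → pyran on quinolinone A closed again (step 9).

Labels: C-a = OCH(aryl) ring-fusion carbon; C-b = ring-fusion CH next to CMe2; C-c = CH carrying the side chain. Quinolinone A carries C-c at its C-3; quinolinone B carries the CMe2–O ring.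
Assumption: the descriptors read from the target SMILES are C-a R, C-b S, C-c S.

**Route**

Step 1
Reactants: 1 2-methylpent-4-en-2-ol
Product: 2 tert-butyldimethyl[(2-methylpent-4-en-2-yl)oxy]silane
Conditions: TBSOTf, 2,6-lutidine, CH2Cl2, 0 °C to rt
Reagents that add atoms: tert-butyldimethylsilyl trifluoromethanesulfonate, CC(C)(C)[Si](C)(C)OS(=O)(=O)C(F)(F)F
Why: Silylation of a hindered tertiary alcohol with the silyl triflate and a hindered pyridine base is standard and masks the OH against the later cationic steps; no stereocentre is involved.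

Step 2
Reactants: 2 tert-butyldimethyl[(2-methylpent-4-en-2-yl)oxy]silane; 3 (E)-but-2-enal
Product: 4 (E)-5-[(tert-butyldimethylsilyl)oxy]-5-methylhex-2-enal
Conditions: 3 (5 equiv), second-generation Hoveyda–Grubbs catalyst RuCl2(=CH-C6H4-2-O-i-Pr)(H2IMes) (3 mol%), CH2Cl2, 40 °C
Reagents that add atoms: none
Why: Olefin cross-metathesis of a terminal alkene with excess crotonaldehyde releases propene and gives the E-enal under thermodynamic control.

Step 3
Reactants: 4 (E)-5-[(tert-butyldimethylsilyl)oxy]-5-methylhex-2-enal; 5 4-hydroxy-1-methylquinolin-2(1H)-one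
Product: 7 (4S)-4-{2-[(tert-butyldimethylsilyl)oxy]-2-methylpropyl}-2-hydroxy-6-methyl-2,3,4,6-tetrahydro-5H-pyrano[3,2-c]quinolin-5-one (lactol; both C-2 anomers), via open-chain Michael aldehyde 6 (not isolated)
Conditions: (R)-2-[diphenyl(trimethylsilyloxy)methyl]pyrrolidine (20 mol%), CH2Cl2, 0 °C to rt
Reagents that add atoms: none
Why: Iminium-catalysed enantioselective intermolecular Michael addition of C-3 of the hydroxyquinolinone to the enal (diarylprolinol silyl ether catalysis, precedented for 4-hydroxycoumarins and 4-hydroxyquinolinones), in which the Ph2C(OSiMe3) group of the (R)-catalyst shields one face of the (E)-iminium ion so that C-c is formed S, followed by spontaneous hemiacetal closure through the 4-OH.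

Step 4
Reactants: 7 lactol
Product: 8 (4S)-4-{2-[(tert-butyldimethylsilyl)oxy]-2-methylpropyl}-6-methyl-3,4-dihydro-2H-pyrano[3,2-c]quinoline-2,5(6H)-dione
Conditions: PhI(OAc)2, TEMPO (10 mol%), CH2Cl2, rt
Reagents that add atoms: none
Why: Oxoammonium-mediated lactol-to-lactone oxidation is mild and leaves the silyl ether, the lactam and the non-epimerisable C-c centre untouched.

Step 5
Reactants: 8 lactone
Product: 9 (4S)-4-{2-[(tert-butyldimethylsilyl)oxy]-2-methylpropyl}-6-methyl-2-[(trimethylsilyl)oxy]-4,6-dihydro-5H-pyrano[3,2-c]quinolin-5-one (silyl ketene acetal; used crude)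
Conditions: Me3SiCl then LiN(SiMe3)2, THF, −78 °C; LiCl filtered off in pentane
Reagents that add atoms: chlorotrimethylsilane, C[Si](C)(C)Cl
Why: Enolisation of the only α-CH2 with in situ O-silylation traps the enolate before the aryl-type ester can fragment to a ketene; C-c is not acidic and is unaffected.

Step 6
Reactants: 9 silyl ketene acetal; 10 2,2-dimethoxypropane
Product: 11 (3R,4S)-4-{2-[(tert-butyldimethylsilyl)oxy]-2-methylpropyl}-3-(2-methoxypropan-2-yl)-6-methyl-3,4-dihydro-2H-pyrano[3,2-c]quinoline-2,5(6H)-dione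
Conditions: 10 (3 equiv), Me3SiOTf (10 mol%), CH2Cl2, −78 °C
Reagents that add atoms: none
Why: Mukaiyama aldol-type addition of the silyl ketene acetal to the oxocarbenium ion from the ketal (Noyori conditions) forms the C-3–CMe2 bond anti to the C-4 substituent (trans, 3R); this centre is only a relay and becomes sp2 in step 8.

Step 7
Reactants: 11 β-methoxy lactone
Product: 12 (3R,4S)-4-{2-[(tert-butyldimethylsilyl)oxy]-2-methylpropyl}-2-hydroxy-3-(2-methoxypropan-2-yl)-6-methyl-2,3,4,6-tetrahydro-5H-pyrano[3,2-c]quinolin-5-one (lactol; both C-2 anomers)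
Conditions: i-Bu2AlH (1.2 equiv), CH2Cl2, −78 °C; aq. KNaC4H4O6
Reagents that add atoms: none
Why: Partial reduction of the activated aryl-type lactone stops at the lactol at −78 °C, while the far less electrophilic N-methyl lactam and the ethers survive.

Step 8
Reactants: 12 lactol; 5 4-hydroxy-1-methylquinolin-2(1H)-one
Product: 14 3-[(1S)-3-[(tert-butyldimethylsilyl)oxy]-1-(4-hydroxy-1-methyl-2-oxo-1,2-dihydroquinolin-3-yl)-3-methylbutyl]-2,2,6-trimethyl-2,6-dihydro-5H-pyrano[3,2-c]quinolin-5-one, via 1-oxatriene 13 (not isolated)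
Conditions: ethylenediammonium diacetate (30 mol%), toluene, 80 °C
Reagents that add atoms: none
Why: Amine-catalysed Knoevenagel condensation of the ring-opened aldehyde with loss of methanol (β-elimination) gives the 1-oxatriene, whose oxa-6π-electrocyclisation closes the 2,2-dimethylpyran as in the classical flindersine synthesis; C-c is untouched and C-b becomes sp2.

Step 9
Reactants: 14 3-substituted N-methylflindersine
Product: 15 O-tert-butyldimethylsilyl ether of the target (C-a R, C-b S, C-c S; cis-fused bis-pyran)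
Conditions: p-TsOH·H2O (10 mol%), ClCH2CH2Cl, 40 °C
Reagents that add atoms: none
Why: Brønsted-acid hydroalkoxylation in which protonation at C-b gives a cation at C-a stabilised by the ring oxygen of quinolinone B and the 4-OH of quinolinone A captures it 6-endo from the opposite face (cis fusion); because the side chain cannot eclipse the gem-dimethyl group (allylic 1,2 strain) the reacting conformer places it trans to CMe2, giving C-a R and C-b S, which should also be the thermodynamic isomer of this reversible closure since only it keeps both the side chain and the C-a–O bond pseudoaxial, away from the lactam carbonyls.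

Step 10
Reactants: 15 silyl ether
Product: 16 target CNP0202276.2 (C-a R, C-b S, C-c S)
Conditions: Bu4NF (3 equiv), THF, 40 °C
Reagents that add atoms: none
Why: Fluoride desilylation of the tertiary silyl ether is neutral to the acid-labile O–C-a linkage and to all three stereocentres.

**Compound list**
1 | 2-methylpent-4-en-2-ol | C=CCC(C)(C)O | starting material
2 | tert-butyldimethyl[(2-methylpent-4-en-2-yl)oxy]silane | C=CCC(C)(C)O[Si](C)(C)C(C)(C)C | intermediate
3 | (E)-but-2-enal (crotonaldehyde) | C/C=C/C=O | starting material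
4 | (E)-5-[(tert-butyldimethylsilyl)oxy]-5-methylhex-2-enal | O=C/C=C/CC(C)(C)O[Si](C)(C)C(C)(C)C | intermediate
5 | 4-hydroxy-1-methylquinolin-2(1H)-one | Cn1c(=O)cc(O)c2ccccc21 | starting material
6 | (3S)-5-[(tert-butyldimethylsilyl)oxy]-3-(4-hydroxy-1-methyl-2-oxo-1,2-dihydroquinolin-3-yl)-5-methylhexanal (open-chain Michael aldehyde, not isolated) | Cn1c(=O)c(c(O)c2ccccc21)[C@H](CC=O)CC(C)(C)O[Si](C)(C)C(C)(C)C | intermediate
7 | (4S)-4-{2-[(tert-butyldimethylsilyl)oxy]-2-methylpropyl}-2-hydroxy-6-methyl-2,3,4,6-tetrahydro-5H-pyrano[3,2-c]quinolin-5-one (lactol, both C-2 anomers) | Cn1c(=O)c2c(c3ccccc31)OC(O)C[C@@H]2CC(C)(C)O[Si](C)(C)C(C)(C)C | intermediate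
8 | (4S)-4-{2-[(tert-butyldimethylsilyl)oxy]-2-methylpropyl}-6-methyl-3,4-dihydro-2H-pyrano[3,2-c]quinoline-2,5(6H)-dione | Cn1c(=O)c2c(c3ccccc31)OC(=O)C[C@@H]2CC(C)(C)O[Si](C)(C)C(C)(C)C | intermediate
9 | (4S)-4-{2-[(tert-butyldimethylsilyl)oxy]-2-methylpropyl}-6-methyl-2-[(trimethylsilyl)oxy]-4,6-dihydro-5H-pyrano[3,2-c]quinolin-5-one | Cn1c(=O)c2c(c3ccccc31)OC(O[Si](C)(C)C)=C[C@@H]2CC(C)(C)O[Si](C)(C)C(C)(C)C | intermediate
10 | 2,2-dimethoxypropane | COC(C)(C)OC | starting material
11 | (3R,4S)-4-{2-[(tert-butyldimethylsilyl)oxy]-2-methylpropyl}-3-(2-methoxypropan-2-yl)-6-methyl-3,4-dihydro-2H-pyrano[3,2-c]quinoline-2,5(6H)-dione | Cn1c(=O)c2c(c3ccccc31)OC(=O)[C@@H](C(C)(C)OC)[C@@H]2CC(C)(C)O[Si](C)(C)C(C)(C)C | intermediate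
12 | (3R,4S)-4-{2-[(tert-butyldimethylsilyl)oxy]-2-methylpropyl}-2-hydroxy-3-(2-methoxypropan-2-yl)-6-methyl-2,3,4,6-tetrahydro-5H-pyrano[3,2-c]quinolin-5-one (lactol, both C-2 anomers) | Cn1c(=O)c2c(c3ccccc31)OC(O)[C@@H](C(C)(C)OC)[C@@H]2CC(C)(C)O[Si](C)(C)C(C)(C)C | intermediate
13 | 3-[(3S)-5-[(tert-butyldimethylsilyl)oxy]-3-(4-hydroxy-1-methyl-2-oxo-1,2-dihydroquinolin-3-yl)-5-methyl-2-(propan-2-ylidene)hexylidene]-1-methylquinoline-2,4(1H,3H)-dione (1-oxatriene, not isolated) | CN1C(=O)C(=CC(=C(C)C)[C@H](CC(C)(C)O[Si](C)(C)C(C)(C)C)c2c(O)c3ccccc3n(C)c2=O)C(=O)c2ccccc21 | intermediate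
14 | 3-[(1S)-3-[(tert-butyldimethylsilyl)oxy]-1-(4-hydroxy-1-methyl-2-oxo-1,2-dihydroquinolin-3-yl)-3-methylbutyl]-2,2,6-trimethyl-2,6-dihydro-5H-pyrano[3,2-c]quinolin-5-one | Cn1c(=O)c2c(c3ccccc31)OC(C)(C)C(=C2)[C@H](CC(C)(C)O[Si](C)(C)C(C)(C)C)c1c(O)c2ccccc2n(C)c1=O | intermediate
15 | O-tert-butyldimethylsilyl ether of the target (C-a R, C-b S, C-c S) | Cn1c(=O)c2c(c3ccccc31)O[C@H]1c3c(c4ccccc4n(C)c3=O)OC(C)(C)[C@H]1[C@@H]2CC(C)(C)O[Si](C)(C)C(C)(C)C | intermediate
16 | CNP0202276.2: cis-fused bis(pyrano[3,2-c]quinolin-5-one) in which C-a (R) bears the ring O of quinolinone A and C-3 of quinolinone B, C-b (S) bears CMe2–O of quinolinone B, and C-c (S) bears CH2C(CH3)2OH and C-3 of quinolinone A | Cn1c(=O)c2c(c3ccccc31)O[C@H]1c3c(c4ccccc4n(C)c3=O)OC(C)(C)[C@H]1[C@@H]2CC(C)(C)O | target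

**Totals**
Total step count: 10. Longest linear sequence: 10 steps (1 → 16); compounds 3, 5 and 10 are bought.

**Three steps most likely to fail, with fallbacks**

Step 6 (ketal addition to a hindered, fragile silyl ketene acetal). The fallback sets out from lactol 7 and comes back at lactol 12, avoiding the lactone oxidation level altogether. Acid-catalysed dehydration of 7 (pyridinium p-toluenesulfonate, toluene, 80 °C, water removed) gives the cyclic enol ether (4S)-4-{2-[(tert-butyldimethylsilyl)oxy]-2-methylpropyl}-6-methyl-4,6-dihydro-5H-pyrano[3,2-c]quinolin-5-one F1. BF3·OEt2-catalysed acetal–enol ether condensation of F1 with 2,2-dimethoxypropane 10 adds the Me2C(OMe) unit at C-3 anti to the C-4 substituent and caps C-2 with methoxide, giving the methyl acetal (3R,4S)-4-{2-[(tert-butyldimethylsilyl)oxy]-2-methylpropyl}-2-methoxy-3-(2-methoxypropan-2-yl)-6-methyl-2,3,4,6-tetrahydro-5H-pyrano[3,2-c]quinolin-5-one F2. Mild hydrolysis (AcOH, H2O, THF) then returns 12.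

Step 8 (one-pot condensation, elimination and electrocyclisation through a tetrasubstituted enal in the presence of a free 4-OH). The fallback sets out from lactol 12 and comes back at 14, splitting the cascade into two controllable stages. With a catalytic Brønsted acid (p-TsOH, CH2Cl2, rt) the oxocarbenium ion of 12 alkylates C-3 of 5 (Friedel–Crafts-type C-glycosylation) to give the 2-aryl pyran (3S,4S)-4-{2-[(tert-butyldimethylsilyl)oxy]-2-methylpropyl}-2-(4-hydroxy-1-methyl-2-oxo-1,2-dihydroquinolin-3-yl)-3-(2-methoxypropan-2-yl)-6-methyl-2,3,4,6-tetrahydro-5H-pyrano[3,2-c]quinolin-5-one F3. Heating F3 with DBU in toluene (90 °C) then opens the pyran to the quinone methide, which enolises, loses methanol and closes by oxa-6π-electrocyclisation to 14.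

Step 9 (diastereoselectivity at C-a and C-b rests on conformational and thermodynamic arguments). The fallback sets out from 2 and 5 and comes back at 15; it builds the two centres by a suprafacial cycloaddition and gives up asymmetric induction for a resolution. Ozonolysis of 2 (O3, CH2Cl2, −78 °C, then Me2S) gives 3-[(tert-butyldimethylsilyl)oxy]-3-methylbutanal F4. Compound 5 and bought 3-methylbut-2-enal (CC(C)=CC=O; pyridine, 110 °C, Knoevenagel/oxa-6π) give N-methylflindersine F5. Heating 5, F4 and excess F5 with ethylenediammonium diacetate in toluene (100 °C) generates 3-{3-[(tert-butyldimethylsilyl)oxy]-3-methylbutylidene}-1-methylquinoline-2,4(1H,3H)-dione F6 in the flask. F6 adds across the chromene double bond of F5 in an inverse-electron-demand hetero-Diels–Alder reaction, which fixes the cis ring fusion and gives racemic 15 F7. Preparative HPLC on a chiral stationary phase then delivers 15.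

**Further compounds**
F1 | step 6 | (4S)-4-{2-[(tert-butyldimethylsilyl)oxy]-2-methylpropyl}-6-methyl-4,6-dihydro-5H-pyrano[3,2-c]quinolin-5-one | Cn1c(=O)c2c(c3ccccc31)OC=C[C@@H]2CC(C)(C)O[Si](C)(C)C(C)(C)C
F2 | step 6 | (3R,4S)-4-{2-[(tert-butyldimethylsilyl)oxy]-2-methylpropyl}-2-methoxy-3-(2-methoxypropan-2-yl)-6-methyl-2,3,4,6-tetrahydro-5H-pyrano[3,2-c]quinolin-5-one | Cn1c(=O)c2c(c3ccccc31)OC(OC)[C@@H](C(C)(C)OC)[C@@H]2CC(C)(C)O[Si](C)(C)C(C)(C)C
F3 | step 8 | (3S,4S)-4-{2-[(tert-butyldimethylsilyl)oxy]-2-methylpropyl}-2-(4-hydroxy-1-methyl-2-oxo-1,2-dihydroquinolin-3-yl)-3-(2-methoxypropan-2-yl)-6-methyl-2,3,4,6-tetrahydro-5H-pyrano[3,2-c]quinolin-5-one | Cn1c(=O)c2c(c3ccccc31)OC(c1c(O)c3ccccc3n(C)c1=O)[C@@H](C(C)(C)OC)[C@@H]2CC(C)(C)O[Si](C)(C)C(C)(C)C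
F4 | step 9 | 3-[(tert-butyldimethylsilyl)oxy]-3-methylbutanal | CC(C)(CC=O)O[Si](C)(C)C(C)(C)C
F5 | step 9 | N-methylflindersine (2,2,6-trimethyl-2,6-dihydro-5H-pyrano[3,2-c]quinolin-5-one) | Cn1c(=O)c2c(c3ccccc31)OC(C)(C)C=C2
F6 | step 9 | 3-{3-[(tert-butyldimethylsilyl)oxy]-3-methylbutylidene}-1-methylquinoline-2,4(1H,3H)-dione | CN1C(=O)C(=CCC(C)(C)O[Si](C)(C)C(C)(C)C)C(=O)c2ccccc21
F7 | step 9 | racemic 15 (1:1 mixture of 15 and its enantiomer) | Cn1c(=O)c2c(c3ccccc31)O[C@H]1c3c(c4ccccc4n(C)c3=O)OC(C)(C)[C@H]1[C@@H]2CC(C)(C)O[Si](C)(C)C(C)(C)C.Cn1c(=O)c2c(c3ccccc31)O[C@@H]1c3c(c4ccccc4n(C)c3=O)OC(C)(C)[C@@H]1[C@H]2CC(C)(C)O[Si](C)(C)C(C)(C)C
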